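(All runs are simulated on assumed constants; scatter was added.)

While racemization adds nothing, the two mirror-image substrates meet the same free catalyst and the same reagent, so one ratio stays constant along a run, whatever those two concentrations do:

s = ln[c(left-handed substrate)/its charge] / ln[c(right-handed substrate)/its charge]

all flasks: left-handed substrate 0.10 M; right-handed substrate 0.10 M; racemization catalyst 0.50 mM; added ligand 0.37 mM

| flask | reagent | free catalyst | remark | time |
|---|---|---|---|---|
| blue | 0.22 M | 0.95 mM | run made earlier |  |
| amber | 0.22 M | 4.1 mM | run made earlier |  |
| midnight | 0.220 M | 5.0 mM |  | 2.5 d |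
| dawn | 0.220 M | 1.2 mM |  | 2.5 d |

| run | time / d | left-handed product / % | right-handed product / % |
|---|---|---|---|
| blue | 0.208 | 1.1 | 0.2 |
| blue | 0.625 | 5.6 | 0.1 |
| blue | 1.25 | 9.7 | 0.2 |
| blue | 1.67 | 13.3 | 0.9 |
| blue | 2.50 | 16.9 | 1.1 |
| amber | 0.500 | 15.5 | 1.2 |
| amber | 1.04 | 25.2 | 1.1 |
| amber | 1.67 | 32.6 | 3.1 |
| amber | 2.08 | 35.8 | 3.1 |
| amber | 2.50 | 38.4 | 3.6 |

(standard deviation of a reading: 0.5 percentage points)

- the winner by excess of left-handed product over right-handed product in the product; "neither" if no more than 2 percentage points parts them (midnight / dawn / neither)
- excess of left-handed product over right-handed product in the product at the end, midnight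
- excess of left-handed product over right-handed product in the product at the end, dawn

The percentages count both substrates together, so I doubled amber's last readings, 38.4% and 3.6%, to get the fractions converted. They gave s = 19.6, the selectivity factor, a reading that carries the scatter of 0.5 percentage points.

The bench rule takes the product excess as (s − 1)/(s + 1), here 90.3%. It holds while the substrates stand about equal. I followed one reagent molecule to its fork:

chance of going left = s·c(left-handed substrate) / [s·c(left-handed substrate) + c(right-handed substrate)]

That chance was 95.1% at the start but 83.1% at amber's end. The excess read at 2.5 d was accordingly 87.8% in blue, and in amber it was 82.9%, less than the rule gives.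

The excess follows conversion, and with reagent and time held alike in the runs and the new flasks, I placed the new flasks by their ratios of free catalyst. Dawn carries 1.26 times blue's free catalyst, and midnight 1.22 times amber's. I scaled amber's logarithm by c(free catalyst), taking the reagent's course as amber's, an approximation:

midnight: −ln(fraction of left-handed substrate left) = 1.78, excess 81.0%

dawn: −ln(fraction of left-handed substrate left) = 0.428, excess 88.3%

So I expected dawn to lead midnight by 7.3 points.

The forecast, which called this “plain kinetic resolution”, named dawn, with 82% for midnight, 1.00 point above my figure, and 88% for dawn.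

    reagent + free catalyst + left-handed substrate → free catalyst + left-handed product (k = 0.0100 L² mol⁻² s⁻¹)
    reagent + free catalyst + right-handed substrate → free catalyst + right-handed product (k = 5.10 × 10⁻⁴ L² mol⁻² s⁻¹)
    left-handed substrate + racemization catalyst ⇌ right-handed substrate + racemization catalyst, rate k3*[racemization catalyst]*[left-handed substrate] forward; the back reaction follows from the equilibrium constant (k = 0.0160 L mol⁻¹ s⁻¹)
    2 racemization catalyst ⇌ resting dimer, settled at all times (K = 4.30 × 10⁵ L mol⁻¹)
    racemization catalyst + added ligand ⇌ idle complex, settled at all times (K = 1.30 × 10⁶ L mol⁻¹)

The flasks gave 81.7% for midnight and 88.0% for dawn, so dawn led. At its start midnight's left-handed step used reagent 20 times as fast as its right-handed step, and midnight's excess had fallen from there to 85.7% after 1.25 d. From the 19% of left-handed substrate left in midnight, s gives 81.8%. A neighbour of midnight with 0.0020 M of free catalyst kept 46% of its left-handed substrate, for which s gives 86.6%, and that flask stood at 86.6%.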